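**Retrosynthetic overview**

1. Target 18 ⇐ its C6 formate 17 ⇐ open-chain (Z)-iodoalkenyl aldehyde 15. The C3–C4 bond and the only ring (cyclohexene C1–C6) are made by an intramolecular Nozaki–Hiyama–Kishi addition.
2. Feature the strategy rests on: in the ring C1(OMe)–C2H=C3(C7H2OBz)–C4(OH)–C5(OBz)–C6(OH), the C5/C6/C1 triad is C3/C4/C5 of D-glucose. Only the C3–C4 bond and the C4 carbinol beside the trisubstituted C2=C3 alkene have to be created.
3. 15 ⇐ furanose lactol 14: periodate excision of glucose C1 opens the chain, turns glucose C2 into the aldehyde (ring C4) and leaves the furanose oxygen O4 as the C6 formate, which serves as the protecting group.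
4. The C2=C3(I)–C7H2OBz unit ⇐ glucose C6 aldehyde 8 by Wittig enal formation, α-iodination, 1,2-reduction and benzoylation.
5. 8 ⇐ diacetone-D-glucose 1 by O3 benzoylation, 5,6-diol release, O6 silylation, O5 methylation, desilylation and oxidation.

Key step: step 13

Remark: glucose (octose) numbering is used for 1–14 and the ring numbering of line 2 for 15–18. Lactol 14 is taken as an anomeric mixture, which is of no consequence because C1 is excised in step 12.

**Route**

Step 1
Reactants: 1 diacetone-D-glucose (1,2:5,6-di-O-isopropylidene-α-D-glucofuranose); 2 benzoyl chloride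
Product: 3 3-O-benzoyl-1,2:5,6-di-O-isopropylidene-α-D-glucofuranose
Conditions: pyridine, DMAP (cat.), CH2Cl2, 0 °C → rt
Reagents that add atoms: none
Why: Esterification of the only free hydroxyl (O3) with the acid chloride places the future C5 benzoate without touching a stereocentre.

Step 2
Reactants: 3 3-O-benzoyl-1,2:5,6-di-O-isopropylidene-α-D-glucofuranose
Product: 4 3-O-benzoyl-1,2-O-isopropylidene-α-D-glucofuranose
Conditions: AcOH–H2O (7:3), 40 °C
Reagents that add atoms: none
Why: Acid-catalysed acetal hydrolysis is selective for the exocyclic 5,6-acetonide because the cis-fused 1,2-acetonide on the furanose is much less labile, and the benzoate is inert to aqueous acetic acid.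

Step 3
Reactants: 4 3-O-benzoyl-1,2-O-isopropylidene-α-D-glucofuranose
Product: 5 3-O-benzoyl-6-O-(tert-butyldimethylsilyl)-1,2-O-isopropylidene-α-D-glucofuranose
Conditions: TBSCl, imidazole, DMF, 0 °C
Reagents that add atoms: tert-butyldimethylsilyl chloride, CC(C)(C)[Si](C)(C)Cl
Why: Silyl ether formation with a bulky silyl chloride discriminates the primary O6 from the secondary O5 on steric grounds, and the short exposure to imidazole at 0 °C should not move the benzoate.

Step 4
Reactants: 5 3-O-benzoyl-6-O-(tert-butyldimethylsilyl)-1,2-O-isopropylidene-α-D-glucofuranose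
Product: 6 3-O-benzoyl-6-O-(tert-butyldimethylsilyl)-1,2-O-isopropylidene-5-O-methyl-α-D-glucofuranose
Conditions: Me3OBF4, 1,8-bis(dimethylamino)naphthalene, 4 Å MS, CH2Cl2, rt
Reagents that add atoms: trimethyloxonium tetrafluoroborate, C[O+](C)C.F[B-](F)(F)F
Why: O-Alkylation with Meerwein's salt under hindered-amine buffering methylates the neutral alcohol without forming an alkoxide, so the O3 benzoate should neither migrate nor cleave as it could under Williamson conditions.

Step 5
Reactants: 6 3-O-benzoyl-6-O-(tert-butyldimethylsilyl)-1,2-O-isopropylidene-5-O-methyl-α-D-glucofuranose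
Product: 7 3-O-benzoyl-1,2-O-isopropylidene-5-O-methyl-α-D-glucofuranose
Conditions: HF·pyridine, pyridine, THF, 0 °C → rt
Reagents that add atoms: none
Why: Fluoride desilylation under buffered, weakly acidic conditions frees O6 without generating a basic alkoxide next to the benzoate.

Step 6
Reactants: 7 3-O-benzoyl-1,2-O-isopropylidene-5-O-methyl-α-D-glucofuranose
Product: 8 3-O-benzoyl-1,2-O-isopropylidene-5-O-methyl-α-D-gluco-hexodialdo-1,4-furanose (C6 aldehyde)
Conditions: Dess–Martin periodinane, CH2Cl2, 0 °C → rt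
Reagents that add atoms: none
Why: Dess–Martin oxidation gives the aldehyde under near-neutral conditions that should not epimerise the α-methoxy centre C5; the aldehyde is used at once.

Step 7
Reactants: 8 C6 aldehyde; 9 (triphenylphosphoranylidene)acetaldehyde
Product: 10 (E)-3-O-benzoyl-6,7-dideoxy-1,2-O-isopropylidene-5-O-methyl-α-D-gluco-oct-6-enodialdo-1,4-furanose (C8 enal)
Conditions: toluene, 70 °C
Reagents that add atoms: none
Why: Wittig olefination with the stabilised formyl ylide needs no base, tolerates the ester and should give the (E)-enal, as stabilised ylides do.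

Step 8
Reactants: 10 (E)-enal
Product: 11 (Z)-3-O-benzoyl-6,7-dideoxy-7-iodo-1,2-O-isopropylidene-5-O-methyl-α-D-gluco-oct-6-enodialdo-1,4-furanose
Conditions: I2, DMAP (0.2 equiv), K2CO3, THF–H2O (1:1), rt
Reagents that add atoms: iodine, II
Why: Amine-catalysed α-iodination of an enal (conjugate addition of DMAP, iodination of the enolate at C7, E1cB loss of DMAP) should return the conjugated system in its more stable geometry, with iodine cis to the C5 chain, which is the (Z)-alkene needed for ring closure.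

Step 9
Reactants: 11 (Z)-α-iodoenal
Product: 12 (Z)-3-O-benzoyl-6,7-dideoxy-7-iodo-1,2-O-isopropylidene-5-O-methyl-α-D-gluco-oct-6-eno-1,4-furanose (8-OH)
Conditions: NaBH4, CeCl3·7H2O, MeOH, −40 °C
Reagents that add atoms: none
Why: Luche 1,2-reduction of the aldehyde is fast at low temperature and should leave the vinyl iodide, the alkene geometry and the benzoate untouched.

Step 10
Reactants: 12 (Z)-iodo allylic alcohol; 2 benzoyl chloride
Product: 13 (Z)-3,8-di-O-benzoyl-6,7-dideoxy-7-iodo-1,2-O-isopropylidene-5-O-methyl-α-D-gluco-oct-6-eno-1,4-furanose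
Conditions: pyridine, DMAP (cat.), CH2Cl2, 0 °C
Reagents that add atoms: none
Why: Esterification of the only free (primary allylic) hydroxyl with the acid chloride installs the C7 benzoate of the target.

Step 11
Reactants: 13 3,8-dibenzoate acetonide
Product: 14 (Z)-3,8-di-O-benzoyl-6,7-dideoxy-7-iodo-5-O-methyl-D-gluco-oct-6-eno-1,4-furanose (lactol, α/β)
Conditions: TFA–H2O (9:1), 0 °C → rt
Reagents that add atoms: water, O
Why: Acid-catalysed hydrolysis of the 1,2-O-isopropylidene acetal exposes the 1,2-diol as the lactol, while the benzoates, the methyl ether and the electron-poor iodoalkene (which disfavours allylic ionisation at C5) should survive the short exposure.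

Step 12
Reactants: 14 lactol
Product: 15 (2S,3R,4R,5Z)-2,7-bis(benzoyloxy)-3-(formyloxy)-6-iodo-4-methoxyhept-5-enal (ring numbering: C4 aldehyde, 5-OBz, 6-OCHO, 1-OMe, (Z)-C2=C3–I, C7H2OBz)
Conditions: NaIO4 on silica gel, CH2Cl2, rt; filter, dry azeotropically (toluene), use crude
Reagents that add atoms: none
Why: Periodate (Malaprade) glycol cleavage of the C1–C2 diol turns glucose C2 into the aldehyde and leaves C1 as a formate on the former ring oxygen, so the chain opens with the C6 oxygen already protected and no stereocentre touched.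

Step 13
Reactants: 15 (Z)-iodoalkenyl formate aldehyde
Product: 17 [(3R,4R,5R,6R)-5-(benzoyloxy)-4-(formyloxy)-6-hydroxy-3-methoxycyclohex-1-en-1-yl]methyl benzoate (6-O-formyl derivative of the target in ring numbering), via alkenylchromium dichloride 16 (not isolated)
Conditions: CrCl2 (6 equiv), NiCl2 (2 mol %), degassed DMF, rt, 0.01 M; aqueous work-up
Reagents that add atoms: none
Why: CrCl2 reduces NiCl2 to zerovalent nickel, which inserts into the C3–I bond; transmetalation to trivalent chromium gives alkenylchromium 16, which adds to the C4 aldehyde and, after hydrolysis of the chromium alkoxide, should give 17. The closest known reaction type is the intramolecular Nozaki–Hiyama–Kishi alkenylation that delivers cyclic allylic alcohols. The cyclohexene closes in a 6-exo-trig mode, the (Z)-alkene holding C3 and C4 within bonding distance and becoming endocyclic. The new C4 stereocentre is controlled by the C5 benzoate and the C3 substituent: in a half-chair transition state with C5–OBz and C6–OCHO equatorial and C1–OMe pseudoaxial, the forming C3–C4 bond is antiperiplanar to the C5–O bond (polar Felkin–Anh) and the chromium-bound carbonyl oxygen sits pseudoaxial to avoid allylic 1,2-strain with C7H2OBz, which places the C4 hydroxyl cis to C5–OBz. The step needs addition to the aldehyde only, which the low basicity and aldehyde selectivity of alkenylchromium reagents should secure in the presence of the formate and both benzoates, and the neutral medium should keep the β-formyloxy aldehyde from eliminating.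

Step 14
Reactants: 17 6-O-formyl cyclohexenol
Product: 18 target, [(3R,4R,5R,6R)-5-(benzoyloxy)-4,6-dihydroxy-3-methoxycyclohex-1-en-1-yl]methyl benzoate
Conditions: KHCO3 (0.3 equiv), MeOH, 0 °C
Reagents that add atoms: none
Why: Base-catalysed transesterification (methanolysis) removes a formate far faster than a benzoate, so brief treatment at 0 °C should unveil the C6 hydroxyl before benzoyl migration can start.

**Compound list**

1 | 1,2:5,6-di-O-isopropylidene-α-D-glucofuranose (diacetone-D-glucose) | CC1(C)OC[C@@H](O1)[C@H]1O[C@@H]2OC(C)(C)O[C@@H]2[C@H]1O | starting material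
2 | benzoyl chloride | O=C(Cl)c1ccccc1 | starting material
3 | 3-O-benzoyl-1,2:5,6-di-O-isopropylidene-α-D-glucofuranose | CC1(C)OC[C@@H](O1)[C@H]1O[C@@H]2OC(C)(C)O[C@@H]2[C@H]1OC(=O)c1ccccc1 | intermediate
4 | 3-O-benzoyl-1,2-O-isopropylidene-α-D-glucofuranose | OC[C@@H](O)[C@H]1O[C@@H]2OC(C)(C)O[C@@H]2[C@H]1OC(=O)c1ccccc1 | intermediate
5 | 3-O-benzoyl-6-O-(tert-butyldimethylsilyl)-1,2-O-isopropylidene-α-D-glucofuranose | CC(C)(C)[Si](C)(C)OC[C@@H](O)[C@H]1O[C@@H]2OC(C)(C)O[C@@H]2[C@H]1OC(=O)c1ccccc1 | intermediate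
6 | 3-O-benzoyl-6-O-(tert-butyldimethylsilyl)-1,2-O-isopropylidene-5-O-methyl-α-D-glucofuranose | CC(C)(C)[Si](C)(C)OC[C@@H](OC)[C@H]1O[C@@H]2OC(C)(C)O[C@@H]2[C@H]1OC(=O)c1ccccc1 | intermediate
7 | 3-O-benzoyl-1,2-O-isopropylidene-5-O-methyl-α-D-glucofuranose | OC[C@@H](OC)[C@H]1O[C@@H]2OC(C)(C)O[C@@H]2[C@H]1OC(=O)c1ccccc1 | intermediate
8 | 3-O-benzoyl-1,2-O-isopropylidene-5-O-methyl-α-D-gluco-hexodialdo-1,4-furanose | O=C[C@@H](OC)[C@H]1O[C@@H]2OC(C)(C)O[C@@H]2[C@H]1OC(=O)c1ccccc1 | intermediate
9 | (triphenylphosphoranylidene)acetaldehyde | O=CC=P(c1ccccc1)(c1ccccc1)c1ccccc1 | starting material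
10 | (E)-3-O-benzoyl-6,7-dideoxy-1,2-O-isopropylidene-5-O-methyl-α-D-gluco-oct-6-enodialdo-1,4-furanose | O=C/C=C/[C@@H](OC)[C@H]1O[C@@H]2OC(C)(C)O[C@@H]2[C@H]1OC(=O)c1ccccc1 | intermediate
11 | (Z)-3-O-benzoyl-6,7-dideoxy-7-iodo-1,2-O-isopropylidene-5-O-methyl-α-D-gluco-oct-6-enodialdo-1,4-furanose | O=C/C(I)=C/[C@@H](OC)[C@H]1O[C@@H]2OC(C)(C)O[C@@H]2[C@H]1OC(=O)c1ccccc1 | intermediate
12 | (Z)-3-O-benzoyl-6,7-dideoxy-7-iodo-1,2-O-isopropylidene-5-O-methyl-α-D-gluco-oct-6-eno-1,4-furanose | OC/C(I)=C/[C@@H](OC)[C@H]1O[C@@H]2OC(C)(C)O[C@@H]2[C@H]1OC(=O)c1ccccc1 | intermediate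
13 | (Z)-3,8-di-O-benzoyl-6,7-dideoxy-7-iodo-1,2-O-isopropylidene-5-O-methyl-α-D-gluco-oct-6-eno-1,4-furanose | O=C(OC/C(I)=C/[C@@H](OC)[C@H]1O[C@@H]2OC(C)(C)O[C@@H]2[C@H]1OC(=O)c1ccccc1)c1ccccc1 | intermediate
14 | (Z)-3,8-di-O-benzoyl-6,7-dideoxy-7-iodo-5-O-methyl-D-gluco-oct-6-eno-1,4-furanose (α/β lactol) | O=C(OC/C(I)=C/[C@@H](OC)[C@H]1OC(O)[C@H](O)[C@H]1OC(=O)c1ccccc1)c1ccccc1 | intermediate
15 | (2S,3R,4R,5Z)-2,7-bis(benzoyloxy)-3-(formyloxy)-6-iodo-4-methoxyhept-5-enal | O=C[C@@H](OC(=O)c1ccccc1)[C@H](OC=O)[C@H](OC)/C=C(\I)COC(=O)c1ccccc1 | intermediate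
16 | alkenylchromium dichloride of 15 (CrCl2 unit in place of iodine at C3, trivalent chromium) | O=C[C@@H](OC(=O)c1ccccc1)[C@H](OC=O)[C@H](OC)/C=C(\[Cr](Cl)Cl)COC(=O)c1ccccc1 | intermediate
17 | [(3R,4R,5R,6R)-5-(benzoyloxy)-4-(formyloxy)-6-hydroxy-3-methoxycyclohex-1-en-1-yl]methyl benzoate | O[C@H]1[C@@H](OC(=O)c2ccccc2)[C@H](OC=O)[C@H](OC)C=C1COC(=O)c2ccccc2 | intermediate
18 | [(3R,4R,5R,6R)-5-(benzoyloxy)-4,6-dihydroxy-3-methoxycyclohex-1-en-1-yl]methyl benzoate (CNP0349013.4) | CO[C@@H]1C=C(COC(=O)c2ccccc2)[C@@H](O)[C@@H](OC(=O)c2ccccc2)[C@@H]1O | target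

**Step count**

Total: 14 steps. Longest linear sequence: 14 steps (1 → 18).

**Steps most likely to fail**

1. Step 13 (ring closure). The alkenylchromium may add to the other face of the aldehyde, so that the C4 hydroxyl ends up trans to the C5 benzoate. The fallback sets out from 15 and comes back at 18; it sets the C4 configuration by SN2 inversion instead of by the addition itself. The cyclisation is run as in step 13 and the C4-epimeric cyclohexenol F1 is collected. Treatment with PPh3, diisopropyl azodicarboxylate and chloroacetic acid (toluene–THF, 0 °C → rt) should give, by Mitsunobu inversion, the 4-O-chloroacetate F2 with the hydroxyl oxygen now cis to C5–OBz; the trans-diequatorial benzoate is poorly placed to participate. KHCO3 in MeOH at 0 °C should then remove the chloroacetyl and formyl groups together and deliver 18.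

2. Step 8 (α-iodination). The γ-methoxy enal may suffer base-promoted side reactions in aqueous carbonate (vinylogous deprotonation at C5 with β-elimination of the ring oxygen, benzoate hydrolysis), or the amine catalyst may turn over poorly. The fallback sets out from 10 and comes back at 16; the halogen is introduced by addition–elimination and the ring is closed from an alkenyl bromide. Br2 in CH2Cl2 at −78 °C should add across C6=C7 to give the 6,7-dibromo aldehyde F3 (not isolated), from which Et3N removes HBr to give the (Z)-7-bromoenal F4. The conditions of steps 9–12 should then lead through the bromo allylic alcohol F5, the bromo 3,8-dibenzoate F6 and the bromo lactol F7 to the bromo formate aldehyde F8. With CrCl2 and catalytic NiCl2 (DMSO, 40–50 °C, since alkenyl bromides insert more slowly) F8 should give the same alkenylchromium 16 and hence 17.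

3. Step 12 (periodate cleavage with the formate kept as protecting group). The α-benzoyloxy aldehyde may lose the formyl group or eliminate formic acid during isolation, drying or exposure to the chromium salts, and the benzoate may migrate during the basic deformylation of step 14. The fallback sets out from 15, taken crude and undried straight from the filtration, and comes back at 18; the formate is exchanged for a silyl ether while the aldehyde is masked. Camphorsulfonic acid and HC(OMe)3 in MeOH (rt) should acetalise the aldehyde and methanolyse the formate to give the hydroxy dimethyl acetal F9. TBSOTf with 2,6-lutidine (CH2Cl2, −78 °C) should give the silyl ether F10. TESOTf with 2,4,6-collidine (CH2Cl2, 0 °C), then water, should cleave the dimethyl acetal without touching the silyl ether or the esters and give the 6-O-TBS aldehyde F11. CrCl2 with catalytic NiCl2 under the conditions of step 13 should take F11, through the alkenylchromium dichloride F12 (not isolated), to the 6-O-TBS cyclohexenol F13. HF·pyridine in THF should then give 18 without any basic step.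

**Further compounds**

F1 | step 13 | [(3R,4R,5R,6S)-5-(benzoyloxy)-4-(formyloxy)-6-hydroxy-3-methoxycyclohex-1-en-1-yl]methyl benzoate (C4 epimer of 17 in ring numbering) | O[C@@H]1[C@@H](OC(=O)c2ccccc2)[C@H](OC=O)[C@H](OC)C=C1COC(=O)c2ccccc2
F2 | step 13 | [(3R,4R,5R,6R)-5-(benzoyloxy)-6-(chloroacetoxy)-4-(formyloxy)-3-methoxycyclohex-1-en-1-yl]methyl benzoate | O=C(CCl)O[C@H]1[C@@H](OC(=O)c2ccccc2)[C@H](OC=O)[C@H](OC)C=C1COC(=O)c2ccccc2
F3 | step 8 | 3-O-benzoyl-6,7-dibromo-6,7-dideoxy-1,2-O-isopropylidene-5-O-methyl-α-D-gluco-octodialdo-1,4-furanose (diastereomer mixture at C6 and C7) | O=CC(Br)C(Br)[C@@H](OC)[C@H]1O[C@@H]2OC(C)(C)O[C@@H]2[C@H]1OC(=O)c1ccccc1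
F4 | step 8 | (Z)-3-O-benzoyl-7-bromo-6,7-dideoxy-1,2-O-isopropylidene-5-O-methyl-α-D-gluco-oct-6-enodialdo-1,4-furanose | O=C/C(Br)=C/[C@@H](OC)[C@H]1O[C@@H]2OC(C)(C)O[C@@H]2[C@H]1OC(=O)c1ccccc1
F5 | step 8 | (Z)-3-O-benzoyl-7-bromo-6,7-dideoxy-1,2-O-isopropylidene-5-O-methyl-α-D-gluco-oct-6-eno-1,4-furanose | OC/C(Br)=C/[C@@H](OC)[C@H]1O[C@@H]2OC(C)(C)O[C@@H]2[C@H]1OC(=O)c1ccccc1
F6 | step 8 | (Z)-3,8-di-O-benzoyl-7-bromo-6,7-dideoxy-1,2-O-isopropylidene-5-O-methyl-α-D-gluco-oct-6-eno-1,4-furanose | O=C(OC/C(Br)=C/[C@@H](OC)[C@H]1O[C@@H]2OC(C)(C)O[C@@H]2[C@H]1OC(=O)c1ccccc1)c1ccccc1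
F7 | step 8 | (Z)-3,8-di-O-benzoyl-7-bromo-6,7-dideoxy-5-O-methyl-D-gluco-oct-6-eno-1,4-furanose (α/β lactol) | O=C(OC/C(Br)=C/[C@@H](OC)[C@H]1OC(O)[C@H](O)[C@H]1OC(=O)c1ccccc1)c1ccccc1
F8 | step 8 | (2S,3R,4R,5Z)-2,7-bis(benzoyloxy)-6-bromo-3-(formyloxy)-4-methoxyhept-5-enal | O=C[C@@H](OC(=O)c1ccccc1)[C@H](OC=O)[C@H](OC)/C=C(\Br)COC(=O)c1ccccc1
F9 | step 12 | (2S,3R,4R,5Z)-2,7-bis(benzoyloxy)-3-hydroxy-6-iodo-4-methoxyhept-5-enal dimethyl acetal | COC(OC)[C@@H](OC(=O)c1ccccc1)[C@H](O)[C@H](OC)/C=C(\I)COC(=O)c1ccccc1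
F10 | step 12 | (2S,3R,4R,5Z)-2,7-bis(benzoyloxy)-3-(tert-butyldimethylsilyloxy)-6-iodo-4-methoxyhept-5-enal dimethyl acetal | COC(OC)[C@@H](OC(=O)c1ccccc1)[C@H](O[Si](C)(C)C(C)(C)C)[C@H](OC)/C=C(\I)COC(=O)c1ccccc1
F11 | step 12 | (2S,3R,4R,5Z)-2,7-bis(benzoyloxy)-3-(tert-butyldimethylsilyloxy)-6-iodo-4-methoxyhept-5-enal | O=C[C@@H](OC(=O)c1ccccc1)[C@H](O[Si](C)(C)C(C)(C)C)[C@H](OC)/C=C(\I)COC(=O)c1ccccc1
F12 | step 12 | alkenylchromium dichloride of F11 (CrCl2 unit in place of iodine, trivalent chromium) | O=C[C@@H](OC(=O)c1ccccc1)[C@H](O[Si](C)(C)C(C)(C)C)[C@H](OC)/C=C(\[Cr](Cl)Cl)COC(=O)c1ccccc1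
F13 | step 12 | [(3R,4R,5R,6R)-5-(benzoyloxy)-4-(tert-butyldimethylsilyloxy)-6-hydroxy-3-methoxycyclohex-1-en-1-yl]methyl benzoate | O[C@H]1[C@@H](OC(=O)c2ccccc2)[C@H](O[Si](C)(C)C(C)(C)C)[C@H](OC)C=C1COC(=O)c2ccccc2
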